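Do not scale the complex with two exchanged in proportion to the ligand charge, and do not read it off a time axis.

| flask | starting complex | incoming ligand | remark | time |
|---|---|---|---|---|
| north-west | 0.094 M (fed, over 10 min) | 0.042 M | run made earlier |  |
| east | 0.094 M (fed, over 10 min) | 0.13 M | run made earlier |  |
| west | 0.094 M (fed, over 10 min) | 0.33 M | run made earlier |  |
| violet | 0.094 M (fed, over 10 min) | 0.0470 M |  | 4.0 h |
| red | 0.094 M (fed, over 10 min) | 0.0940 M |  | 4.0 h |
| ochre | 0.094 M (fed, over 10 min) | 0.376 M |  | 4.0 h |

| run | time / h | complex with two exchanged / % | complex with one exchanged / % |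
|---|---|---|---|
| north-west | 0.250 | 0 | 1.6 |
| north-west | 0.500 | 0 | 4.1 |
| north-west | 1.33 | 0 | 9.0 |
| north-west | 3.00 | 0.8 | 15.9 |
| east | 0.250 | 0.3 | 5.1 |
| east | 0.500 | 0.1 | 11.4 |
| east | 1.33 | 1.2 | 23.7 |
| east | 3.00 | 5.9 | 39.5 |
| west | 0.333 | 0.3 | 18.0 |
| west | 1.00 | 4.7 | 39.3 |
| west | 2.00 | 15.4 | 50.7 |
| west | 3.00 | 24.6 | 53.7 |

(readings scatter by 0.5 percentage points)

- the analysis behind the earlier runs scatters by 0.5 percentage points, standard deviation

- final complex with two exchanged, as a percentage of the starting complex charged, for each flask in turn (violet, red, ochre)

Take both exchanges as first order in free ligand and divide the rate of the second by the rate of the first: ligand level and time drop out. What remains is the second exchange's gain per starting complex lost, equal to s times the ratio of complex with one exchanged to starting complex. Over the last interval of the west run this reads 0.402: the selectivity factor s, the second exchange's rate constant over the first. Doubt it: the assumption is untested. The east run, at a different ligand level, reads 0.471, but its rise is 4.7 percentage points with 0.5 points of scatter on each reading, so keep s.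

With f the fraction of starting complex left, integration gives complex with one exchanged as (f^s − f)/(1 − s), and complex with two exchanged as the remainder of the charge.

Now f is needed. Use −ln f per molar of ligand charged as a clock. At 3.00 h it reads 4.63 M⁻¹ in the west run, 4.65 M⁻¹ in the east run and 4.35 M⁻¹ in the north-west run, so it carries across charges. Extending the west run's last hourly rise to 4.0 h is the obvious step, but that rise shrinks from 1.52 M⁻¹ to 1.35 M⁻¹. Shrink the next rise in the same ratio, which puts the clock at 5.83 M⁻¹. My reckoning then gives f of 76.0%, 57.8% and 11.2% for violet, red and ochre, and complex with two exchanged of 1.33%, 4.70% and 38.2%.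

The forecast, “Integrating to 4 h with ligand depletion”, gives 1.2%, 4.5% and 39%, near these figures but not the same.

The flasks give 1.17%, 4.30% and 39.6%.

    incoming ligand ⇌ dormant form (K = 0.831, k = 0.0313 min⁻¹)
    starting complex + incoming ligand → leaving ligand + complex with one exchanged (k = 0.0574 M⁻¹ min⁻¹)
    complex with one exchanged + incoming ligand → leaving ligand + complex with two exchanged (k = 0.0232 M⁻¹ min⁻¹)

Put the starting complex left in the red flask, 60%, into the rule with s: it gives 4.27% of complex with two exchanged, against 4.30% in the flask. The ochre flask's 11% gives 39.4%, against 39.6%. Two things acting together keep the red flask's complex with two exchanged at 4.30%, the falling level of incoming ligand and the length of the run: the red run with that level held reaches 18.6%, and the red run left until 40.0 h reaches 22.0%.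

(The data were generated by integration for an exercise, noise included.)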